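**Strategy.** The target is cut at the central sp2–sp2 single bond (C2–C3) of the (E,E)-buta-1,3-diene that links C2 of dihydropyran ring B (3-methyl half, fused to tropolone ring A) to C2 of dihydropyran ring C (fused to tropolone ring D). This bond lies between two trans-CH=CH units, remote from all stereocentres, so one stereoretentive Suzuki–Miyaura coupling of an (E)-alkenyl iodide with an (E)-alkenyl boronate, both carrying free tropolones, forms it and delivers the unprotected target directly. Each partner is a complete dihydropyranotropolone, made in one step by enantioselective hetero-Diels–Alder reaction of a common tropolone ortho-quinone methide (from chemoenzymatically made stipitaldehyde) with a 1-iodo- or 1-boryl-1,3-diene.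

Key step: step 7

Assumption: the two tropolone tautomers (C7=O/C8–OH and C8=O/C7–OH) interconvert freely, so every tropolone is drawn as in the target; cyclohepta[b]pyran numbering (O1, C2–C4, C4a, C5–C9, C9a) is used.
Assumption: the (R)-configured acid catalyst is taken to give the 2R series in steps 5 and 6; should a trial run show the opposite sense, its (S)-antipode is used instead.
Assumption: 1 is a catalogue compound, TropB and TropC are used as recombinant enzymes, and the R configuration drawn for 2 is the one attributed to TropB and is erased in the same pot.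
Assumption: the quinone methide 10 cannot be stored; each cycloaddition generates it afresh from 4 under the catalyst, and it is entered in the scheme once, at step 5, where it first forms.

Step 1
Reactants: 1 2,4-dihydroxy-3,6-dimethylbenzaldehyde (3-methylorcinaldehyde)
Product: 3 stipitaldehyde, via dearomatised ortho-quinol 2 (not isolated)
Conditions: TropB, TropC, NADP+ (cat.), D-glucose, glucose dehydrogenase, α-ketoglutarate, FeSO4 (cat.), sodium ascorbate, air, KH2PO4/K2HPO4 buffer pH 7.5, 30 °C
Reagents that add atoms: dioxygen (O=O)
Why: This is the native two-enzyme sequence of fungal tropolone biosynthesis, in which a flavin-dependent monooxygenase (TropB) effects hydroxylative dearomatisation at C3 and an α-ketoglutarate-dependent non-heme-iron dioxygenase (TropC) effects oxidative ring expansion that inserts the C3 methyl carbon into the ring, the quaternary centre of 2 being lost on aromatisation.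

Step 2
Reactants: 3 stipitaldehyde
Product: 4 2,4-dihydroxy-5-(hydroxymethyl)-6-methylcyclohepta-2,4,6-trien-1-one
Conditions: NaBH4, THF/MeOH, 0 °C; then NaH2PO4 (aq) to pH 6
Reagents that add atoms: none
Why: Borohydride 1,2-reduction of the aldehyde should give the ortho-hydroxybenzylic-type alcohol, since the ring is present as the unreactive tropolonate and the cold, buffered quench avoids premature quinone methide formation.

Step 3
Reactants: 5 bis(pinacolato)borylmethane; 6 acrolein
Product: 7 (E)-2-(buta-1,3-dien-1-yl)-4,4,5,5-tetramethyl-1,3,2-dioxaborolane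
Conditions: lithium 2,2,6,6-tetramethylpiperidide, THF, 0 °C; then 6, −78 °C → rt
Reagents that add atoms: none
Why: Boron-Wittig olefination, in which the lithiated geminal bis(boronate) adds 1,2 to the aldehyde and syn B–O elimination should give the trans-alkenyl boronate.

Step 4
Reactants: 8 (E)-but-2-enal (crotonaldehyde)
Product: 9 (1E,3E)-1-iodopenta-1,3-diene
Conditions: CrCl2, CHI3, THF, 0 °C → rt, dark
Reagents that add atoms: iodoform (IC(I)I)
Why: Takai olefination, in which the geminal dichromium species from CHI3 adds to the aldehyde and eliminates to the (E)-iodoalkene while the existing E double bond is untouched.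

Step 5
Reactants: 4 2,4-dihydroxy-5-(hydroxymethyl)-6-methylcyclohepta-2,4,6-trien-1-one; 9 (1E,3E)-1-iodopenta-1,3-diene
Product: 11 (2R,3R)-8-hydroxy-2-[(E)-2-iodoethenyl]-3,5-dimethyl-3,4-dihydrocyclohepta[b]pyran-7(2H)-one, via tropolone ortho-quinone methide 10 (not isolated)
Conditions: (R)-3,3'-bis(2,4,6-triisopropylphenyl)-1,1'-binaphthyl-2,2'-diyl N-triflylphosphoramide (10 mol%), 9 (3 equiv), 5 Å MS, CHCl3, 0 °C → rt, dark
Reagents that add atoms: none
Why: Proposed new method: the strong chiral Brønsted acid should ionise the benzylic-type alcohol of 4 to the hydroxytropylium-stabilised quinone methide 10, held as a hydrogen-bonded contact ion pair through its C4 carbonyl oxygen and the neighbouring tropolone OH, so that the electron-richer propenyl double bond of 9 (the iodoalkene being deactivated) adds in an inverse-electron-demand [4+2] with CH2 bonding to the methyl-bearing carbon and oxygen to the allyl-cation-like carbon; suprafacial addition to the E alkene gives the 2,3-trans pair and the chiral anion is meant to select the alkene face that makes C2 (and with it C3) R; the closest known reactions are the chiral N-triflylphosphoramide-catalysed enantioselective hetero-Diels–Alder reaction of ortho-hydroxybenzylic alcohols with unactivated styrenes and the uncatalysed thermal cycloaddition of tropolone ortho-quinone methides with alkenes.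

Step 6
Reactants: 4 2,4-dihydroxy-5-(hydroxymethyl)-6-methylcyclohepta-2,4,6-trien-1-one; 7 (E)-2-(buta-1,3-dien-1-yl)-4,4,5,5-tetramethyl-1,3,2-dioxaborolane
Product: 12 (2R)-8-hydroxy-5-methyl-2-[(E)-2-(4,4,5,5-tetramethyl-1,3,2-dioxaborolan-2-yl)ethenyl]-3,4-dihydrocyclohepta[b]pyran-7(2H)-one
Conditions: (R)-3,3'-bis(2,4,6-triisopropylphenyl)-1,1'-binaphthyl-2,2'-diyl N-triflylphosphoramide (10 mol%), 7 (3 equiv), 5 Å MS, CHCl3, 0 °C → rt
Reagents that add atoms: none
Why: Proposed new method: the catalyst should ionise a fresh portion of 4 exactly as in step 5, and the resulting catalyst-bound chiral ion pair (the transient 10 once more) should be attacked at its CH2 terminus by the unsubstituted terminal carbon of the vinyl group of 7 (the boryl-substituted double bond being the electron-poorer one), after which ring closure by the C4 oxygen on the internal carbon gives the 2-alkenyl pyran with the E-alkenyl boronate intact, the chiral anion being meant to select the alkene face that gives 2R; the closest known reactions are the chiral N-triflylphosphoramide-catalysed hetero-Diels–Alder reaction of in situ generated ortho-quinone methides with unactivated alkenes and the thermal cycloaddition of tropolone ortho-quinone methides.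

Step 7
Reactants: 11 (2R,3R)-8-hydroxy-2-[(E)-2-iodoethenyl]-3,5-dimethyl-3,4-dihydrocyclohepta[b]pyran-7(2H)-one; 12 (2R)-8-hydroxy-5-methyl-2-[(E)-2-(4,4,5,5-tetramethyl-1,3,2-dioxaborolan-2-yl)ethenyl]-3,4-dihydrocyclohepta[b]pyran-7(2H)-one
Product: 13 (2R,3R)-8-hydroxy-2-{(1E,3E)-4-[(2R)-8-hydroxy-5-methyl-7-oxo-2,3,4,7-tetrahydrocyclohepta[b]pyran-2-yl]buta-1,3-dien-1-yl}-3,5-dimethyl-3,4-dihydrocyclohepta[b]pyran-7(2H)-one (CNP0332980.1)
Conditions: Pd(dppf)Cl2·CH2Cl2 (5 mol%), K3PO4 (aq), THF, rt, degassed, dark; then pH 5 buffer, aqueous EDTA wash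
Reagents that add atoms: none
Why: Zerovalent palladium inserts into the C(sp2)–I bond of 11 with retention, the alkenyl group of 12 is transferred from the hydroxide-activated boronate with retention, and reductive elimination forms the central sp2–sp2 bond, so both E geometries pass unchanged into the (E,E)-diene. The closest known reaction type is the Suzuki–Miyaura alkenyl–alkenyl coupling used for stereodefined polyenes. The step closes no ring and creates no stereocentre, and the three existing centres lie two or more atoms from the reacting carbons. The selectivity needed is reaction at C–I in preference to ionisation of the two allylic tropolonyl ether C–O bonds, which would scramble C2 of rings B and C; under the basic conditions both tropolones are tropolonate anions, which should make the pyran oxygens very poor leaving groups, and oxidative addition to an alkenyl iodide is fast at room temperature. The chelating diphosphine is chosen to keep palladium from being held as a tropolonate chelate, and aqueous phosphate supplies the hydroxo/borate transmetalation pathway. Acidification to pH 5 and the EDTA wash should return the free bis-tropolone.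

**Compound list**

1 | 2,4-dihydroxy-3,6-dimethylbenzaldehyde (3-methylorcinaldehyde) | Cc1cc(O)c(C)c(O)c1C=O | starting material
2 | (3R)-2,3-dihydroxy-3,6-dimethyl-4-oxocyclohexa-1,5-diene-1-carbaldehyde (dearomatised ortho-quinol, not isolated) | O=CC1=C(O)[C@@](C)(O)C(=O)C=C1C | intermediate
3 | stipitaldehyde (tropolone bearing 4-OH, 5-CHO and 6-CH3; 2,4-dihydroxy-7-methyl-5-oxocyclohepta-1,3,6-triene-1-carbaldehyde) | O=Cc1c(C)cc(=O)c(O)cc1O | intermediate
4 | 2,4-dihydroxy-5-(hydroxymethyl)-6-methylcyclohepta-2,4,6-trien-1-one | OCc1c(C)cc(=O)c(O)cc1O | intermediate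
5 | bis(pinacolato)borylmethane (2,2'-methylenebis(4,4,5,5-tetramethyl-1,3,2-dioxaborolane)) | CC1(C)OB(CB2OC(C)(C)C(C)(C)O2)OC1(C)C | starting material
6 | acrolein (prop-2-enal) | C=CC=O | starting material
7 | (E)-2-(buta-1,3-dien-1-yl)-4,4,5,5-tetramethyl-1,3,2-dioxaborolane | C=C/C=C/B1OC(C)(C)C(C)(C)O1 | intermediate
8 | (E)-but-2-enal (crotonaldehyde) | C/C=C/C=O | starting material
9 | (1E,3E)-1-iodopenta-1,3-diene | C/C=C/C=C/I | intermediate
10 | 2-hydroxy-6-methyl-5-methylidenecyclohepta-2,6-diene-1,4-dione (tropolone ortho-quinone methide, not isolated) | C=C1C(C)=CC(=O)C(O)=CC1=O | intermediate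
11 | (2R,3R)-8-hydroxy-2-[(E)-2-iodoethenyl]-3,5-dimethyl-3,4-dihydrocyclohepta[b]pyran-7(2H)-one (2,3-trans; rings A and B) | Cc1cc(=O)c(O)cc2c1C[C@@H](C)[C@H](/C=C/I)O2 | intermediate
12 | (2R)-8-hydroxy-5-methyl-2-[(E)-2-(4,4,5,5-tetramethyl-1,3,2-dioxaborolan-2-yl)ethenyl]-3,4-dihydrocyclohepta[b]pyran-7(2H)-one (rings C and D) | CC1(C)OB(/C=C/[C@H]2CCc3c(C)cc(=O)c(O)cc3O2)OC1(C)C | intermediate
13 | (2R,3R)-8-hydroxy-2-{(1E,3E)-4-[(2R)-8-hydroxy-5-methyl-7-oxo-2,3,4,7-tetrahydrocyclohepta[b]pyran-2-yl]buta-1,3-dien-1-yl}-3,5-dimethyl-3,4-dihydrocyclohepta[b]pyran-7(2H)-one (CNP0332980.1) | Cc1cc(=O)c(O)cc2c1C[C@@H](C)[C@H](/C=C/C=C/[C@H]1CCc3c(C)cc(=O)c(O)cc3O1)O2 | target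

**Step count.** Total: 7 steps. Longest linear sequence: 4 steps (steps 1, 2, 5, 7; equally 1, 2, 6, 7).

**Steps most likely to fail**

Step 5 (Proposed new method). The ion pair between the chiral anion and a methide that carries no substituent may discriminate the two alkene faces poorly, and a stepwise allyl-cation pathway may let the 2,3-trans relationship leak to cis. Fallback with known chemistry, setting out from 4 and 9: the uncatalysed thermal cycloaddition (toluene, 5 Å MS, 90 °C, dark, BHT), a known reaction of tropolone ortho-quinone methides with alkenes, should give the trans adduct as the racemate, that is 11 together with its mirror image, (2S,3S)-8-hydroxy-2-[(E)-2-iodoethenyl]-3,5-dimethyl-3,4-dihydrocyclohepta[b]pyran-7(2H)-one F1. Preparative supercritical-fluid chromatography on a polysaccharide chiral stationary phase then separates the two, and the (2R,3R) enantiomer rejoins the route as 11.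

Step 6 (Proposed new method). Facial discrimination may again be insufficient, and association of the boronate with the tropolone oxygens may loosen the ion pair further. Fallback with known chemistry, setting out from 4: acid-catalysed Hosomi–Sakurai-type benzylic allylation of 4 with allyltrimethylsilane (diphenyl phosphate cat., CH2Cl2), which runs through the same transient quinone methide, should give 5-(but-3-en-1-yl)-2,4-dihydroxy-6-methylcyclohepta-2,4,6-trien-1-one F2. Cross-metathesis with allyl methyl carbonate (Hoveyda–Grubbs second-generation catalyst, CH2Cl2, 40 °C) should then give 5-[(E)-5-(methoxycarbonyloxy)pent-3-en-1-yl]-2,4-dihydroxy-6-methylcyclohepta-2,4,6-trien-1-one F3. Tsuji–Trost asymmetric allylic etherification (Pd2(dba)3·CHCl3, DACH-phenyl Trost ligand of the enantiomeric series that gives 2R, AcOH, CH2Cl2, rt) should close the six-membered pyran to (2R)-2-ethenyl-8-hydroxy-5-methyl-3,4-dihydrocyclohepta[b]pyran-7(2H)-one F4. A second cross-metathesis, with vinylboronic acid pinacol ester and the same catalyst, should give the (E)-alkenyl boronate and rejoin the route at 12.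

Step 7 (key step). Palladium may be sequestered as tropolonate chelates of the substrates and product so that transmetalation stalls, and a long-lived zerovalent palladium pool could then begin to ionise the allylic C–O bonds. Fallback, setting out from 11 and 12: each tropolone is masked as its pivalate (PivCl, Et3N, CH2Cl2, 0 °C), each drawn as one of two acyl-shift isomers. This gives (2R,3R)-2-[(E)-2-iodoethenyl]-3,5-dimethyl-7-oxo-2,3,4,7-tetrahydrocyclohepta[b]pyran-8-yl pivalate F5 and (2R)-5-methyl-7-oxo-2-[(E)-2-(4,4,5,5-tetramethyl-1,3,2-dioxaborolan-2-yl)ethenyl]-2,3,4,7-tetrahydrocyclohepta[b]pyran-8-yl pivalate F6. These are coupled under anhydrous fluoride conditions (Pd(PPh3)4, CsF, THF, rt) to the bis-pivalate of 13 F7. Mild methanolysis (K2CO3, MeOH, 0 °C) then returns to the route at 13.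

**Further compounds**

F1 | step 5 | (2S,3S)-8-hydroxy-2-[(E)-2-iodoethenyl]-3,5-dimethyl-3,4-dihydrocyclohepta[b]pyran-7(2H)-one (enantiomer of 11, formed with 11 as the racemate) | Cc1cc(=O)c(O)cc2c1C[C@H](C)[C@@H](/C=C/I)O2
F2 | step 6 | 5-(but-3-en-1-yl)-2,4-dihydroxy-6-methylcyclohepta-2,4,6-trien-1-one | C=CCCc1c(C)cc(=O)c(O)cc1O
F3 | step 6 | 5-[(E)-5-(methoxycarbonyloxy)pent-3-en-1-yl]-2,4-dihydroxy-6-methylcyclohepta-2,4,6-trien-1-one | COC(=O)OC/C=C/CCc1c(C)cc(=O)c(O)cc1O
F4 | step 6 | (2R)-2-ethenyl-8-hydroxy-5-methyl-3,4-dihydrocyclohepta[b]pyran-7(2H)-one | C=C[C@H]1CCc2c(C)cc(=O)c(O)cc2O1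
F5 | step 7 | (2R,3R)-2-[(E)-2-iodoethenyl]-3,5-dimethyl-7-oxo-2,3,4,7-tetrahydrocyclohepta[b]pyran-8-yl pivalate | Cc1cc(=O)c(OC(=O)C(C)(C)C)cc2c1C[C@@H](C)[C@H](/C=C/I)O2
F6 | step 7 | (2R)-5-methyl-7-oxo-2-[(E)-2-(4,4,5,5-tetramethyl-1,3,2-dioxaborolan-2-yl)ethenyl]-2,3,4,7-tetrahydrocyclohepta[b]pyran-8-yl pivalate | CC1(C)OB(/C=C/[C@H]2CCc3c(C)cc(=O)c(OC(=O)C(C)(C)C)cc3O2)OC1(C)C
F7 | step 7 | bis-pivalate of 13 (both tropolone hydroxyls acylated) | Cc1cc(=O)c(OC(=O)C(C)(C)C)cc2c1C[C@@H](C)[C@H](/C=C/C=C/[C@H]1CCc3c(C)cc(=O)c(OC(=O)C(C)(C)C)cc3O1)O2
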